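## Retrosynthetic overview

1. Presumed biogenesis: a prenyl cation adds to a carbon-bound prenyl group of a dearomatised acylphloroglucinol. The resulting tertiary cation is captured by the acyl-bearing enol carbon (ring A). The enol-dione bridge is then cut out oxidatively, and the remaining carboxyl oxygen closes on the oxidised acyl-bearing carbon (ring B).
2. Last disconnection: the same tertiary-cation/enol-carbon closure, run on a monocyclic 5-acylfuran-2,4-dione. The cation comes from the isopropenyl end of an (R)-lavandulyl chain, which is a "prenylated prenyl" group. This step sets the second bridgehead.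
3. Ring B: the carboxyl oxygen attacks the brominated (oxidised) carbon of an open-chain 3,5-diketo ester. The two carbons that nature excises are never installed.
4. Open chain: Claisen acylation of a quaternary β-keto ester with the (R)-2-methylbutanoyl unit. The quaternary carbon comes from tert-butyl acetoacetate by lavandulylation followed by asymmetric prenylation.
5. Ring order: ring B (γ-lactone) first, so that the carboxyl oxygen cannot compete for the cation, then ring A (cyclohexanone).

Assumption: (R)-lavandulol (the lavender-oil alcohol) and (R)-2-methylbutanoic acid are bought as the catalogue enantiomers.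

## Route

**Step 1**
Reactants: 1 (R)-lavandulol
Product: 2 (3R)-3-(iodomethyl)-2,6-dimethylhepta-1,5-diene [(R)-lavandulyl iodide]
Conditions: I2, PPh3, imidazole, CH2Cl2, 0 °C to rt
Reagents that add atoms: iodine, [I][I]
Why: Appel-type (Garegg–Samuelsson) iodination is an SN2 displacement of the oxyphosphonium group at the primary carbon, so both alkenes and the neighbouring stereocentre are untouched (descriptor stays R).

**Step 2**
Reactants: 2 (R)-lavandulyl iodide; 3 tert-butyl acetoacetate
Product: 4 tert-butyl (4S)-2-acetyl-7-methyl-4-(prop-1-en-2-yl)oct-6-enoate (about 1:1 at C2)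
Conditions: NaH, THF/DMF 4:1, 0 °C; then 2, 55 °C
Reagents that add atoms: none
Why: In this acetoacetic ester alkylation the soft, weakly basic sodium enolate displaces the primary iodide by SN2 at carbon with little elimination; C4 is untouched, and the new C2 centre does not matter because step 3 flattens it again.

**Step 3**
Reactants: 4 tert-butyl (4S)-2-acetyl-7-methyl-4-(prop-1-en-2-yl)oct-6-enoate; 5 prenyl bromide
Product: 6 tert-butyl (2S,4S)-2-acetyl-7-methyl-2-(3-methylbut-2-enyl)-4-(prop-1-en-2-yl)oct-6-enoate
Conditions: 4,4-dibutyl-2,6-bis(3,4,5-trifluorophenyl)-4,5-dihydro-3H-dinaphtho[2,1-c:1',2'-e]azepinium bromide (2 mol %, using the enantiomer that gives 2S), CsOH·H2O, toluene, −30 °C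
Reagents that add atoms: none
Why: In this asymmetric phase-transfer alkylation of an α-substituted β-keto ester, the tight ion pair with the chiral ammonium ion leaves one enolate face open to the allylic bromide and sets the quaternary centre as 2S under catalyst control (sense to be confirmed in a test run), and the minor 2R diastereomer is removed on silica.

**Step 4**
Reactants: 6 tert-butyl (2S,4S)-2-acetyl-7-methyl-2-(3-methylbut-2-enyl)-4-(prop-1-en-2-yl)oct-6-enoate; 7 (R)-2-methylbutanoic acid
Product: 9 tert-butyl (2S,4S)-7-methyl-2-(3-methylbut-2-enyl)-2-[(4R)-4-methyl-3-oxohexanoyl]-4-(prop-1-en-2-yl)oct-6-enoate, via acyl imidazolide 8 (not isolated)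
Conditions: 7, 1,1'-carbonyldiimidazole, THF, rt; separately 6, LiN(SiMe3)2, THF, −78 °C; combine, −78 to 0 °C; dilute aq. HCl quench
Reagents that add atoms: 1,1'-carbonyldiimidazole, O=C(n1ccnc1)n1ccnc1 (its imidazolyl group enters 8 only)
Why: In this crossed Claisen acylation the acetyl CH3 is the only enolisable position of 6, its lithium enolate attacks the acyl imidazolide, and the released imidazolide deprotonates the 1,3-diketone and stops further reaction; no stereocentre is formed and the R centre of 7 never meets free strong base.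

**Step 5**
Reactants: 9 tert-butyl (2S,4S)-7-methyl-2-(3-methylbut-2-enyl)-2-[(4R)-4-methyl-3-oxohexanoyl]-4-(prop-1-en-2-yl)oct-6-enoate
Product: 11 (3S)-3-(3-methylbut-2-enyl)-5-[(2R)-2-methylbutanoyl]-3-[(2S)-5-methyl-2-(prop-1-en-2-yl)hex-4-enyl]furan-2,4(3H,5H)-dione (C5 epimers, largely enolised), via bromodiketone 10 (not isolated)
Conditions: NBS (1.0 equiv), CH2Cl2, 0 °C; solvent switch to MeCN, 65 °C, N2 sweep
Reagents that add atoms: N-bromosuccinimide, O=C1CCC(=O)N1Br (bromine enters 10 only)
Why: Bromination of the enolised 1,3-diketone is far faster than attack on the alkenes and is followed by the classical γ-halo-β-keto ester to tetronic acid cyclisation, an intramolecular SN2 by the ester carbonyl oxygen in which tert-butyl leaves as tert-butyl bromide; the new C5 centre is enolisable and is fixed only in step 6.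

**Step 6**
Reactants: 11 (3S)-3-(3-methylbut-2-enyl)-5-[(2R)-2-methylbutanoyl]-3-[(2S)-5-methyl-2-(prop-1-en-2-yl)hex-4-enyl]furan-2,4(3H,5H)-dione
Product: 13 (1S,3S,5S)-4,4-dimethyl-5-[(2R)-2-methylbutanoyl]-1,3-bis(3-methylbut-2-enyl)-6-oxabicyclo[3.2.1]octane-7,8-dione, via tertiary cation 12 (not isolated)
Conditions: [N,N'-bis(3,5-di-tert-butylsalicylidene)cyclohexane-1,2-diaminato]cobalt (Co(C36H52N2O2), divalent cobalt, 5 mol %), N-fluoro-2,4,6-trimethylpyridinium triflate (1.5 equiv), (Me2SiH)2O (1.5 equiv), PhCF3, rt
Reagents that add atoms: none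
Why: Proposed new method: the cobalt hydride made from the fluorocobalt species and the silane gives a hydrogen atom only to the unhindered 1,1-disubstituted alkene (the trisubstituted prenyl groups react far more slowly), the tertiary radical is oxidised through an alkylcobalt to cation 12, and the planar enol carbon C5 of the acylfuranone, held three atoms away, captures it through a chair-like six-membered transition state with the C3 prenyl group equatorial, so the tether forces the new bridgehead to be 5S and no other diastereomer can form; the closest known reaction types are cobalt–salen hydrogen-atom-transfer/radical–polar-crossover Markovnikov hydrofunctionalisation of alkenes with oxygen, nitrogen, arene and 1,3-dicarbonyl nucleophiles and the tertiary-cation closure of dearomatised acylphloroglucinols to bicyclo[3.3.1]nonanetriones.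

## Compound list

1 | (R)-lavandulol, (2R)-5-methyl-2-(prop-1-en-2-yl)hex-4-en-1-ol | OC[C@H](CC=C(C)C)C(C)=C | starting material
2 | (R)-lavandulyl iodide, (3R)-3-(iodomethyl)-2,6-dimethylhepta-1,5-diene | IC[C@H](CC=C(C)C)C(C)=C | intermediate
3 | tert-butyl acetoacetate | CC(=O)CC(=O)OC(C)(C)C | starting material
4 | tert-butyl (4S)-2-acetyl-7-methyl-4-(prop-1-en-2-yl)oct-6-enoate (C2 epimers) | CC(=O)C(C[C@H](CC=C(C)C)C(C)=C)C(=O)OC(C)(C)C | intermediate
5 | prenyl bromide, 1-bromo-3-methylbut-2-ene | CC(C)=CCBr | starting material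
6 | tert-butyl (2S,4S)-2-acetyl-7-methyl-2-(3-methylbut-2-enyl)-4-(prop-1-en-2-yl)oct-6-enoate | CC(=O)[C@](CC=C(C)C)(C[C@H](CC=C(C)C)C(C)=C)C(=O)OC(C)(C)C | intermediate
7 | (R)-2-methylbutanoic acid | CC[C@@H](C)C(=O)O | starting material
8 | 1-[(2R)-2-methylbutanoyl]imidazole | CC[C@@H](C)C(=O)n1ccnc1 | intermediate
9 | tert-butyl (2S,4S)-7-methyl-2-(3-methylbut-2-enyl)-2-[(4R)-4-methyl-3-oxohexanoyl]-4-(prop-1-en-2-yl)oct-6-enoate | CC[C@@H](C)C(=O)CC(=O)[C@](CC=C(C)C)(C[C@H](CC=C(C)C)C(C)=C)C(=O)OC(C)(C)C | intermediate
10 | tert-butyl (2S,4S)-2-[(4R)-2-bromo-4-methyl-3-oxohexanoyl]-7-methyl-2-(3-methylbut-2-enyl)-4-(prop-1-en-2-yl)oct-6-enoate | CC[C@@H](C)C(=O)C(Br)C(=O)[C@](CC=C(C)C)(C[C@H](CC=C(C)C)C(C)=C)C(=O)OC(C)(C)C | intermediate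
11 | (3S)-3-(3-methylbut-2-enyl)-5-[(2R)-2-methylbutanoyl]-3-[(2S)-5-methyl-2-(prop-1-en-2-yl)hex-4-enyl]furan-2,4(3H,5H)-dione | CC[C@@H](C)C(=O)C1OC(=O)[C@@](CC=C(C)C)(C[C@H](CC=C(C)C)C(C)=C)C1=O | intermediate
12 | tertiary carbocation from 11 (2-propyl cation centre in place of the isopropenyl group) | CC[C@@H](C)C(=O)C1OC(=O)[C@@](CC=C(C)C)(C[C@H](CC=C(C)C)[C+](C)C)C1=O | intermediate
13 | (1S,3S,5S)-4,4-dimethyl-5-[(2R)-2-methylbutanoyl]-1,3-bis(3-methylbut-2-enyl)-6-oxabicyclo[3.2.1]octane-7,8-dione | CC[C@@H](C)C(=O)[C@@]12OC(=O)[C@@](CC=C(C)C)(C[C@H](CC=C(C)C)C1(C)C)C2=O | target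

Total step count: 6. Longest linear sequence: 6 (1 → 2 → 4 → 6 → 9 → 11 → 13).

## Steps most likely to fail

(a) **The closure of 11 (step 6).**
- Risk: the cation may be taken by the enol oxygen, giving a pyran-fused enol ether, or by the neighbouring prenyl alkene instead of by carbon.
- Fallback, from 11 back to 13: the one-step radical–polar closure is replaced by a discrete tertiary halide and a chelate-controlled ionisation. Markovnikov hydrochlorination of the isopropenyl group alone (Co(BF4)2·6H2O with a salicylidene amino-acid ligand, TsCl, PhSiH3, EtOH, rt) gives the tertiary chloride F1. At −78 °C in CH2Cl2, TiCl4 with 2,6-di-tert-butylpyridine as proton trap binds both diketone oxygens as a titanium chelate and ionises the carbon–chlorine bond. Only the central carbon is then free to attack (α-tert-alkylation of a chelated 1,3-dicarbonyl), and this gives 13.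

(b) **The asymmetric prenylation of 4 (step 3).**
- Risk: the bulky lavandulyl substituent may erode the facial selectivity of the ion pair.
- Fallback, from 4 back to 6: catalyst control is replaced by a covalently bound auxiliary. Condensing 4 with valine tert-butyl ester (enantiomer as required for 6; cat. TsOH, benzene, water separator) gives the hydrogen-bonded enamino ester F2. LDA in toluene with one equivalent of a donor additive, chosen for the 2S face, gives a chelated lithioenamine whose isopropyl group blocks one face. Prenyl bromide then gives the quaternary ketimine F3, and mild aqueous acid hydrolysis gives 6.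

(c) **The bromination/lactonisation of 9 (step 5).**
- Risk: bromodiketone 10 can hand its bromine to the alkenes on warming, or it may close sluggishly.
- Fallback, from 6 back to 11: the lactone is built before the acyl group is attached. The lithium enolate of 6 (LiN(SiMe3)2, THF, −78 °C) is brominated with NBS to the bromomethyl ketone F4, which is no bromonium donor and closes at a primary carbon on warming in MeCN to the furandione F5. Its C5 enolate (LiN(SiMe3)2, −78 °C) is then acylated with 8 to give 11.

## Further compounds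

F1 | step 6 | (3S)-3-[(2S)-2-(2-chloropropan-2-yl)-5-methylhex-4-enyl]-3-(3-methylbut-2-enyl)-5-[(2R)-2-methylbutanoyl]furan-2,4(3H,5H)-dione | CC[C@@H](C)C(=O)C1OC(=O)[C@@](CC=C(C)C)(C[C@H](CC=C(C)C)C(C)(C)Cl)C1=O
F2 | step 3 | tert-butyl (Z)-3-[(1-tert-butoxy-3-methyl-1-oxobutan-2-yl)amino]-2-[(2S)-5-methyl-2-(prop-1-en-2-yl)hex-4-enyl]but-2-enoate (the valine unit is drawn without its configuration here and in F3) | C/C(NC(C(C)C)C(=O)OC(C)(C)C)=C(\C[C@H](CC=C(C)C)C(C)=C)C(=O)OC(C)(C)C
F3 | step 3 | tert-butyl (2S,4S)-2-[1-(1-tert-butoxy-3-methyl-1-oxobutan-2-yl)iminoethyl]-7-methyl-2-(3-methylbut-2-enyl)-4-(prop-1-en-2-yl)oct-6-enoate | CC(=NC(C(C)C)C(=O)OC(C)(C)C)[C@](CC=C(C)C)(C[C@H](CC=C(C)C)C(C)=C)C(=O)OC(C)(C)C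
F4 | step 5 | tert-butyl (2S,4S)-2-(bromoacetyl)-7-methyl-2-(3-methylbut-2-enyl)-4-(prop-1-en-2-yl)oct-6-enoate | BrCC(=O)[C@](CC=C(C)C)(C[C@H](CC=C(C)C)C(C)=C)C(=O)OC(C)(C)C
F5 | step 5 | (3S)-3-(3-methylbut-2-enyl)-3-[(2S)-5-methyl-2-(prop-1-en-2-yl)hex-4-enyl]furan-2,4(3H,5H)-dione | C1OC(=O)[C@@](CC=C(C)C)(C[C@H](CC=C(C)C)C(C)=C)C1=O
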